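**Retrosynthetic overview**
1. Target 19 comes from 17 by one hydrogenation that saturates the stilbene between rings C and D and removes the only O-benzyl group.
2. Key disconnection: the C(aryl)–OMe bond of ring B. Ring B is made aromatic last, from 2-benzyl-1,3-dione 14, by C–O bond formation with methanol plus dehydrogenation; this fixes OH on one side of the CH2 bridge and OMe on the other.
3. 14 comes from dione 5 and aldehyde 12 by reductive Knoevenagel alkylation, which places the bridge on the carbon between the two ring B oxygens.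
4. 5 comes from stilbene 3 (Heck reaction of 1 with 2, then reduction of the resorcinol ring to the dione). 12 comes from 6 by two SNAr C–O bond formations (OBn para, OMe ortho) and a Heck reaction with 11.
5. Ring order: rings A, C and D are bought as arenes; ring B is bought as a resorcinol, dearomatised in step 2 and re-formed as the arene in step 7.

Assumption: the target has no stereocentre, stereogenic axis or stereogenic double bond, so "single enantiomer" is read as the one achiral compound given.

**Step 1**
Reactants: 1 5-bromobenzene-1,3-diol; 2 2-methoxy-4-vinylphenol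
Product: 3 5-[(E)-2-(4-hydroxy-3-methoxyphenyl)ethenyl]benzene-1,3-diol
Conditions: Pd(OAc)2 (2 mol %), P(o-tol)3 (4 mol %), NaOAc (1.5 equiv), DMF, 110 °C
Reagents that add atoms: none
Why: Mizoroki–Heck reaction, in which oxidative addition into the C–Br bond (both OH groups are meta to bromine and do not deactivate it), syn-insertion of the styrene and syn-β-hydride elimination give the E-stilbene, and the weak acetate base leaves the phenols un-ionised.

**Step 2**
Reactants: 3 5-[(E)-2-(4-hydroxy-3-methoxyphenyl)ethenyl]benzene-1,3-diol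
Product: 5 5-[2-(4-hydroxy-3-methoxyphenyl)ethyl]cyclohexane-1,3-dione, via bibenzyl triol 4 (not isolated)
Conditions: H2 (10 bar), 5% Pd/C, NaOH (1.2 equiv), H2O, 50 °C; then HCl to pH 2
Reagents that add atoms: none
Why: Catalytic hydrogenation in which the alkene is saturated first and the resorcinol monoanion then takes up one H2 and stops at the β-diketonate (a vinylogous carboxylate that resists further reduction), the established resorcinol-to-cyclohexane-1,3-dione reduction, while the guaiacol ring is not reduced on Pd/C at 50 °C.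

**Step 3**
Reactants: 6 2-bromo-4,6-difluorobenzaldehyde; 7 benzyl alcohol
Product: 8 4-(benzyloxy)-2-bromo-6-fluorobenzaldehyde
Conditions: BnOH (1.0 equiv), K2CO3 (1.5 equiv), DMF, 50 °C
Reagents that add atoms: benzyl alcohol (7), OCc1ccccc1
Why: Nucleophilic aromatic substitution (addition–elimination) in which the 4-fluorine, activated by the para formyl group and not crowded by it, reacts first, the new alkoxy group deactivates the ring against a second substitution, and fluoride leaves far faster than bromide.

**Step 4**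
Reactants: 8 4-(benzyloxy)-2-bromo-6-fluorobenzaldehyde; 9 sodium methoxide
Product: 10 4-(benzyloxy)-2-bromo-6-methoxybenzaldehyde
Conditions: NaOMe (1.2 equiv), MeOH/THF, 60 °C
Reagents that add atoms: sodium methoxide (9), C[O-].[Na+]
Why: Second nucleophilic aromatic substitution, in which the remaining fluorine ortho to the formyl group is displaced by methoxide while the bromide, a much poorer leaving group in addition–elimination, stays.

**Step 5**
Reactants: 10 4-(benzyloxy)-2-bromo-6-methoxybenzaldehyde; 11 3-vinylphenol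
Product: 12 4-(benzyloxy)-2-[(E)-2-(3-hydroxyphenyl)ethenyl]-6-methoxybenzaldehyde
Conditions: Pd(OAc)2 (2 mol %), P(o-tol)3 (4 mol %), NaOAc (1.5 equiv), DMF, 110 °C
Reagents that add atoms: none
Why: Mizoroki–Heck reaction of an aryl bromide that is activated by the ortho formyl group and is meta to both alkoxy groups, giving the E-stilbene by syn-insertion and syn-β-hydride elimination.

**Step 6**
Reactants: 5 5-[2-(4-hydroxy-3-methoxyphenyl)ethyl]cyclohexane-1,3-dione; 12 4-(benzyloxy)-2-[(E)-2-(3-hydroxyphenyl)ethenyl]-6-methoxybenzaldehyde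
Product: 14 2-{[4-(benzyloxy)-2-methoxy-6-[(E)-2-(3-hydroxyphenyl)ethenyl]phenyl]methyl}-5-[2-(4-hydroxy-3-methoxyphenyl)ethyl]cyclohexane-1,3-dione, via alkylidene dione 13 (not isolated)
Conditions: L-proline (20 mol %), diethyl 1,4-dihydro-2,6-dimethylpyridine-3,5-dicarboxylate (Hantzsch ester, 1.1 equiv), EtOH, 40 °C
Reagents that add atoms: none
Why: Organocatalytic three-component reductive alkylation, in which proline-catalysed Knoevenagel condensation gives alkylidene dione 13 and its electron-poor exocyclic C=C is reduced at once by hydride transfer from the Hantzsch ester, so the benzyl group sits on C2 between the two carbonyls while the stilbene, the benzyl ether and the free phenols are untouched.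

**Step 7**
Reactants: 14 2-{[4-(benzyloxy)-2-methoxy-6-[(E)-2-(3-hydroxyphenyl)ethenyl]phenyl]methyl}-5-[2-(4-hydroxy-3-methoxyphenyl)ethyl]cyclohexane-1,3-dione; 15 methanol
Product: 17 2-{[4-(benzyloxy)-2-methoxy-6-[(E)-2-(3-hydroxyphenyl)ethenyl]phenyl]methyl}-5-[2-(4-hydroxy-3-methoxyphenyl)ethyl]-3-methoxyphenol, via methyl enol ether 16 (not isolated)
Conditions: MeOH, TsOH·H2O (10 mol %), 3 Å MS, 60 °C; then evaporate, DMSO, Pd(OCOCF3)2 (5 mol %), 2-(dimethylamino)pyridine (10 mol %), 3 Å MS, O2 (1 atm), 80 °C
Reagents that add atoms: methanol (15), CO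
Why: Proposed new method: a one-flask desymmetrising dehydrogenative O-methylation of a 2-benzylcyclohexane-1,3-dione, in which acid-catalysed condensation with methanol can form only one enol ether C–O bond per dione (vinylogous ester 16, phenols not being etherified), a divalent palladium enolate at C6 of the remaining ketone then undergoes β-hydride elimination, the 3-methoxycyclohexa-2,5-dienone tautomerises irreversibly to the phenol and O2 reoxidises the palladium hydride, so the OH/OMe pattern of ring B and the arene are set together; the closest known reaction type is the aerobic palladium-catalysed dehydrogenation of cyclohexenones to phenols (and the iodine/methanol aromatisation of cyclohexenones to anisoles), not yet shown as a single desymmetrising operation on 2-(arylmethyl)-1,3-diones carrying free phenols and a stilbene.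

**Step 8**
Reactants: 17 2-{[4-(benzyloxy)-2-methoxy-6-[(E)-2-(3-hydroxyphenyl)ethenyl]phenyl]methyl}-5-[2-(4-hydroxy-3-methoxyphenyl)ethyl]-3-methoxyphenol
Product: 19 2-{[4-hydroxy-2-methoxy-6-[2-(3-hydroxyphenyl)ethyl]phenyl]methyl}-5-[2-(4-hydroxy-3-methoxyphenyl)ethyl]-3-methoxyphenol, via bibenzyl benzyl ether 18 (not isolated)
Conditions: H2 (1 atm), 10% Pd/C, EtOAc/MeOH 1:1, rt
Reagents that add atoms: none
Why: Heterogeneous hydrogenation and hydrogenolysis, in which the stilbene C=C is saturated and the single benzyl ether is then cleaved, while the aryl methyl ethers and the diarylmethane are inert under neutral conditions and no stereocentre is formed.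

**Compound list**
1 | 5-bromobenzene-1,3-diol (5-bromoresorcinol) | Oc1cc(O)cc(Br)c1 | starting material
2 | 2-methoxy-4-vinylphenol | COc1cc(C=C)ccc1O | starting material
3 | 5-[(E)-2-(4-hydroxy-3-methoxyphenyl)ethenyl]benzene-1,3-diol | COc1cc(/C=C/c2cc(O)cc(O)c2)ccc1O | intermediate
4 | 5-[2-(4-hydroxy-3-methoxyphenyl)ethyl]benzene-1,3-diol (bibenzyl triol, not isolated) | COc1cc(CCc2cc(O)cc(O)c2)ccc1O | intermediate
5 | 5-[2-(4-hydroxy-3-methoxyphenyl)ethyl]cyclohexane-1,3-dione (achiral; keto/enol mixture) | COc1cc(CCC2CC(=O)CC(=O)C2)ccc1O | intermediate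
6 | 2-bromo-4,6-difluorobenzaldehyde | O=Cc1c(F)cc(F)cc1Br | starting material
7 | benzyl alcohol | OCc1ccccc1 | starting material
8 | 4-(benzyloxy)-2-bromo-6-fluorobenzaldehyde | O=Cc1c(F)cc(OCc2ccccc2)cc1Br | intermediate
9 | sodium methoxide | C[O-].[Na+] | starting material
10 | 4-(benzyloxy)-2-bromo-6-methoxybenzaldehyde | COc1cc(OCc2ccccc2)cc(Br)c1C=O | intermediate
11 | 3-vinylphenol | C=Cc1cccc(O)c1 | starting material
12 | 4-(benzyloxy)-2-[(E)-2-(3-hydroxyphenyl)ethenyl]-6-methoxybenzaldehyde | COc1cc(OCc2ccccc2)cc(/C=C/c2cccc(O)c2)c1C=O | intermediate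
13 | 2-{[4-(benzyloxy)-2-methoxy-6-[(E)-2-(3-hydroxyphenyl)ethenyl]phenyl]methylidene}-5-[2-(4-hydroxy-3-methoxyphenyl)ethyl]cyclohexane-1,3-dione (racemic, axial chirality of the 4-substituted alkylidenecyclohexane type; not isolated) | O=C1CC(CCc2ccc(O)c(OC)c2)CC(=O)C1=Cc1c(OC)cc(OCc2ccccc2)cc1/C=C/c1cccc(O)c1 | intermediate
14 | 2-{[4-(benzyloxy)-2-methoxy-6-[(E)-2-(3-hydroxyphenyl)ethenyl]phenyl]methyl}-5-[2-(4-hydroxy-3-methoxyphenyl)ethyl]cyclohexane-1,3-dione (keto/enol mixture; C2/C5 relative configuration undefined and lost on aromatisation) | O=C1CC(CCc2ccc(O)c(OC)c2)CC(=O)C1Cc1c(OC)cc(OCc2ccccc2)cc1/C=C/c1cccc(O)c1 | intermediate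
15 | methanol | CO | starting material
16 | 2-{[4-(benzyloxy)-2-methoxy-6-[(E)-2-(3-hydroxyphenyl)ethenyl]phenyl]methyl}-5-[2-(4-hydroxy-3-methoxyphenyl)ethyl]-3-methoxycyclohex-2-en-1-one (racemic at C5; not isolated) | O=C1CC(CCc2ccc(O)c(OC)c2)CC(OC)=C1Cc1c(OC)cc(OCc2ccccc2)cc1/C=C/c1cccc(O)c1 | intermediate
17 | 2-{[4-(benzyloxy)-2-methoxy-6-[(E)-2-(3-hydroxyphenyl)ethenyl]phenyl]methyl}-5-[2-(4-hydroxy-3-methoxyphenyl)ethyl]-3-methoxyphenol | COc1cc(CCc2cc(O)c(Cc3c(/C=C/c4cccc(O)c4)cc(OCc4ccccc4)cc3OC)c(OC)c2)ccc1O | intermediate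
18 | 2-{[4-(benzyloxy)-2-methoxy-6-[2-(3-hydroxyphenyl)ethyl]phenyl]methyl}-5-[2-(4-hydroxy-3-methoxyphenyl)ethyl]-3-methoxyphenol (not isolated) | COc1cc(CCc2cc(O)c(Cc3c(CCc4cccc(O)c4)cc(OCc4ccccc4)cc3OC)c(OC)c2)ccc1O | intermediate
19 | 2-{[4-hydroxy-2-methoxy-6-[2-(3-hydroxyphenyl)ethyl]phenyl]methyl}-5-[2-(4-hydroxy-3-methoxyphenyl)ethyl]-3-methoxyphenol (achiral) | COc1cc(CCc2cc(O)c(Cc3c(CCc4cccc(O)c4)cc(O)cc3OC)c(OC)c2)ccc1O | target

**Totals**
Total step count: 8.
Longest linear sequence: 6 steps (steps 3, 4, 5, 6, 7 and 8, from 6 to 19).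

**Three steps most likely to fail**

Step 7 (the proposed new step). The enol ether may hydrolyse back to the dione before it is dehydrogenated, giving the unmethylated resorcinol, or the palladium catalyst may be held up by the free phenols or the stilbene. The fallback uses known chemistry and sets out from 14. The methyl enol ether 16 is made as in the first stage (MeOH, TsOH·H2O, 3 Å MS) and is now isolated. Kinetic deprotonation at C6 with LiN(iPr)2 (3.3 equiv, THF, −78 °C) and trapping with Me3SiCl gives 3-{[4-(benzyloxy)-2-methoxy-6-[(E)-2-(3-trimethylsilyloxyphenyl)ethenyl]phenyl]methyl}-4-methoxy-6-[2-(3-methoxy-4-trimethylsilyloxyphenyl)ethyl]-2-(trimethylsilyloxy)cyclohexa-1,3-diene F1, in which both phenols are silylated as well. Saegusa–Ito oxidation with Pd(OAc)2 (1.1 equiv, MeCN, rt) gives the dienone, which tautomerises to the phenol. Dilute HCl work-up removes the two aryl silyl ethers and the sequence comes back to the route at 17.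

Step 6. The aldehyde 12 is electron-rich and carries two ortho substituents, so the Knoevenagel condensation may be too slow and the Hantzsch ester may be spent unproductively. The fallback sets out from 12 and does not need a condensation at the hindered carbonyl. NaBH4 (MeOH, 0 °C) gives {4-(benzyloxy)-2-[(E)-2-(3-hydroxyphenyl)ethenyl]-6-methoxyphenyl}methanol F2. Acid-catalysed dehydrative C-benzylation of dione 5 (2 equiv) with this alcohol (Bi(OSO2CF3)3 5 mol %, MeNO2, 50 °C) proceeds by an SN1 pathway through the 2,4-dialkoxybenzyl cation, a known reaction of electron-rich benzylic alcohols with cyclic 1,3-diones. It comes back to the route at 14.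

Step 3. The ortho fluorine may compete with the para fluorine, which would put the benzyloxy and methoxy groups on the wrong positions of ring C after step 4. The fallback sets out from 1 and fixes the pattern by phenol chemistry of known regioselectivity. Vilsmeier–Haack formylation (POCl3, DMF, MeCN, 0 °C to rt; then H2O) gives 2-bromo-4,6-dihydroxybenzaldehyde F3. BnBr with NaHCO3 in MeCN at 80 °C benzylates only the 4-OH, because the 6-OH is hydrogen-bonded to the aldehyde, and gives 4-(benzyloxy)-2-bromo-6-hydroxybenzaldehyde F4. MeI with K2CO3 in DMF then methylates the remaining OH and the sequence comes back to the route at 10, replacing steps 3 and 4 by three steps.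

**Further compounds**
F1 | step 7 | 3-{[4-(benzyloxy)-2-methoxy-6-[(E)-2-(3-trimethylsilyloxyphenyl)ethenyl]phenyl]methyl}-4-methoxy-6-[2-(3-methoxy-4-trimethylsilyloxyphenyl)ethyl]-2-(trimethylsilyloxy)cyclohexa-1,3-diene (racemic) | C[Si](C)(C)OC1=CC(CCc2ccc(O[Si](C)(C)C)c(OC)c2)CC(OC)=C1Cc1c(OC)cc(OCc2ccccc2)cc1/C=C/c1cccc(O[Si](C)(C)C)c1
F2 | step 6 | {4-(benzyloxy)-2-[(E)-2-(3-hydroxyphenyl)ethenyl]-6-methoxyphenyl}methanol | COc1cc(OCc2ccccc2)cc(/C=C/c2cccc(O)c2)c1CO
F3 | step 3 | 2-bromo-4,6-dihydroxybenzaldehyde | O=Cc1c(O)cc(O)cc1Br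
F4 | step 3 | 4-(benzyloxy)-2-bromo-6-hydroxybenzaldehyde | O=Cc1c(O)cc(OCc2ccccc2)cc1Br
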